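The pyranone ring (O1, C2, C3, C4, C4a, C8a) is disconnected at C2–C3. The key step exploits that C2 bears the ring oxygen O1 and adjoins C3, whose hydroxyl oxygen can share C2 as an acetal: the precursor is a seven-membered 1,3-benzodioxepine silyl enol ether in which C2 sits between O1 and that oxygen. A chiral silylium ion pair opens the racemic acetal to a planar O1=C2 oxocarbenium ion; the C3=C4 enol ether recloses on it, so the oxygen leaves the ring (seven to six), C2–C3 forms and C2 is set, after which C3 is funnelled to trans. Silyl groups mask both phenols; the prenyl group is in place from the start.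

Key step: step 6

Remark: flavanone numbering (O1, C2, C3, C4, C4a, C5–C8, C8a, B ring primed) is used throughout, also for the atoms of 8 and 9 that end up at these positions; the target is (2R,3R), 2,3-trans.
Assumption: aldehyde 6 is bought (it is one silylation away from vanillin); which antipode of the imidodiphosphorimidate catalyst gives 2R cannot be predicted and must be settled by a screen.

Step 1
Reactants: 1 1-(2,6-dihydroxy-4-methoxyphenyl)ethanone; 2 1-bromo-3-methylbut-2-ene (prenyl bromide)
Product: 3 1-[2,6-dihydroxy-4-methoxy-3-(3-methylbut-2-enyl)phenyl]ethanone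
Conditions: 10% aq KOH, 0 °C → rt
Reagents that add atoms: prenyl bromide (2), CC(C)=CCBr
Why: C-alkylation of the acylphloroglucinol phenoxide in water (C-attack favoured by solvation of oxygen); C3 and C5 of 1 are equivalent, so only one mono-C-prenyl isomer can form and no stereocenter arises.

Step 2
Reactants: 3 1-[2,6-dihydroxy-4-methoxy-3-(3-methylbut-2-enyl)phenyl]ethanone
Product: 4 1-[2-hydroxy-4-methoxy-3-(3-methylbut-2-enyl)-6-(triisopropylsilyloxy)phenyl]ethanone
Conditions: TIPSCl (1.05 equiv), imidazole, DMF, 0 °C → rt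
Reagents that add atoms: triisopropylsilyl chloride, CC(C)[Si](Cl)(C(C)C)C(C)C
Why: Silyl ether formation in which the bulky silyl chloride should take the phenol flanked by H and leave the prenyl-flanked phenol, the one that has to become O1, free and chelated.

Step 3
Reactants: 4 1-[2-hydroxy-4-methoxy-3-(3-methylbut-2-enyl)-6-(triisopropylsilyloxy)phenyl]ethanone
Product: 5 2-hydroxy-1-[2-hydroxy-4-methoxy-3-(3-methylbut-2-enyl)-6-(triisopropylsilyloxy)phenyl]ethanone
Conditions: KHMDS (3 equiv), THF, −78 °C; 2-(phenylsulfonyl)-3-phenyloxaziridine, −78 °C; AcOH quench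
Reagents that add atoms: 2-(phenylsulfonyl)-3-phenyloxaziridine, O=S(=O)(N1OC1c1ccccc1)c1ccccc1
Why: Davis oxidation, in which the potassium enolate of the methyl ketone (the phenol is deprotonated as well) attacks the oxaziridine oxygen to give the primary α-hydroxy ketone, while the reagent leaves the prenyl alkene alone.

Step 4
Reactants: 5 2-hydroxy-1-[2-hydroxy-4-methoxy-3-(3-methylbut-2-enyl)-6-(triisopropylsilyloxy)phenyl]ethanone; 6 4-(tert-butyldimethylsilyloxy)-3-methoxybenzaldehyde
Product: 8 (±)-2-[4-(tert-butyldimethylsilyloxy)-3-methoxyphenyl]-8-methoxy-9-(3-methylbut-2-enyl)-6-(triisopropylsilyloxy)-4H-1,3-benzodioxepin-5-one, via bis-trimethylsilyl ether 7 (not isolated)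
Conditions: TMSCl, Et3N, CH2Cl2, 0 °C, filter; then 6, TMSOTf (5 mol %), CH2Cl2, −78 → −30 °C; pyridine quench
Reagents that add atoms: 4-(tert-butyldimethylsilyloxy)-3-methoxybenzaldehyde (6), COc1cc(C=O)ccc1O[Si](C)(C)C(C)(C)C
Why: Noyori acetalisation, in which the bis-silyl ether and the aldehyde condense under catalytic silyl triflate with loss of hexamethyldisiloxane and close the seven-membered aryl/alkyl acetal at low temperature, where the prenyl group is safe; the acetal carbon forms racemic, which does not matter because step 6 erases it.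

Step 5
Reactants: 8 (±)-2-[4-(tert-butyldimethylsilyloxy)-3-methoxyphenyl]-8-methoxy-9-(3-methylbut-2-enyl)-6-(triisopropylsilyloxy)-4H-1,3-benzodioxepin-5-one
Product: 9 (±)-2-[4-(tert-butyldimethylsilyloxy)-3-methoxyphenyl]-8-methoxy-9-(3-methylbut-2-enyl)-5-(triethylsilyloxy)-6-(triisopropylsilyloxy)-2H-1,3-benzodioxepine
Conditions: KHMDS, THF, −78 °C; TESCl, −78 → −40 °C; Et3N-buffered work-up
Reagents that add atoms: triethylsilyl chloride, CC[Si](Cl)(CC)CC
Why: Kinetic enolisation at the only enolisable position and O-silylation of the potassium enolate; the ring fixes the enol ether geometry, with the acetal oxygen cis to the aryl carbon C4a.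

Step 6
Reactants: 9 (±)-2-[4-(tert-butyldimethylsilyloxy)-3-methoxyphenyl]-8-methoxy-9-(3-methylbut-2-enyl)-5-(triethylsilyloxy)-6-(triisopropylsilyloxy)-2H-1,3-benzodioxepine
Product: 12 (2R,3R)-2-[4-(tert-butyldimethylsilyloxy)-3-methoxyphenyl]-3-hydroxy-7-methoxy-8-(3-methylbut-2-enyl)-5-(triisopropylsilyloxy)chroman-4-one, via cis-3-O-triethylsilyl ketone 10 (not isolated), via cis-3-hydroxy ketone 11 (not isolated)
Conditions: enantiopure imidodiphosphorimidate acid (3 mol %, the form that gives 2R), allylSiEt3 (5 mol %), toluene, −60 °C; then MeOH, −60 → 0 °C; evaporate; DBU (0.2 equiv), CH2Cl2, rt, Ar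
Reagents that add atoms: none
Why: Proposed new method: the silylated chiral imidodiphosphorimidate (a confined silylium Lewis acid) silylates the acetal oxygen on C3 of racemic 9 and cleaves its bond to C2, so that both enantiomers give the same (E)-configured O1=C2 oxocarbenium ion paired with the chiral anion; the tethered silyl enol ether carbon C3 then adds to C2 and the silyl group on the C4 oxygen returns to the catalyst, a net 1,2 oxygen-to-carbon shift of the acetal carbon that contracts the seven-membered dioxepine to the six-membered pyranone. The closest known reaction types are the Petasis–Ferrier rearrangement of cyclic enol acetals (same ion pair, but a 1,3 shift with no change in ring size) and imidodiphosphorimidate-catalysed Mukaiyama-type additions of enol silanes to oxocarbenium ions made from acetals; the 1,2 relationship and the intramolecular, enantioconvergent setting are unproven. The pyranone ring closes in a 6-(enolendo)-endo-trig mode through a half-chair, C3 attacking perpendicular to the oxocarbenium plane. C2 (R) is set by the chiral counter-anion shielding one face of the planar cation, whereas C3 should emerge cis (3S, axial silyloxy, compound 10) because its oxygen is held cis to C4a in the enol ether, as for a (Z)-alkene in a Prins chair. After acid methanolysis of the labile 3-O-triethylsilyl group (11), DBU equilibrates only the enolisable C3 to the diequatorial, hydrogen-bonded trans ketol (3R). The step needs facial control at C2 and attack through C3 rather than C4: the first rests on the catalyst, the second on the substrate (C4 attack would be a 5-endo closure and only C3 is activated by the enol silane), and C2 is safe under DBU because the silylated 4'-oxygen prevents quinone methide opening.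

Step 7
Reactants: 12 (2R,3R)-2-[4-(tert-butyldimethylsilyloxy)-3-methoxyphenyl]-3-hydroxy-7-methoxy-8-(3-methylbut-2-enyl)-5-(triisopropylsilyloxy)chroman-4-one
Product: 13 (2R,3R)-3,5-dihydroxy-2-(4-hydroxy-3-methoxyphenyl)-7-methoxy-8-(3-methylbut-2-enyl)chroman-4-one (target)
Conditions: TBAF, AcOH (1:1), THF, 0 °C
Reagents that add atoms: none
Why: Fluoride cleavage of the two aryl silyl ethers under acetic acid buffering, which keeps the 4'-phenol protonated so that neither C2 (quinone methide opening) nor C3 (enolisation) should be disturbed.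

Compound list
1 | 1-(2,6-dihydroxy-4-methoxyphenyl)ethanone | CC(=O)c1c(O)cc(OC)cc1O | starting material
2 | 1-bromo-3-methylbut-2-ene (prenyl bromide) | CC(C)=CCBr | starting material
3 | 1-[2,6-dihydroxy-4-methoxy-3-(3-methylbut-2-enyl)phenyl]ethanone | CC(=O)c1c(O)cc(OC)c(CC=C(C)C)c1O | intermediate
4 | 1-[2-hydroxy-4-methoxy-3-(3-methylbut-2-enyl)-6-(triisopropylsilyloxy)phenyl]ethanone | CC(=O)c1c(O[Si](C(C)C)(C(C)C)C(C)C)cc(OC)c(CC=C(C)C)c1O | intermediate
5 | 2-hydroxy-1-[2-hydroxy-4-methoxy-3-(3-methylbut-2-enyl)-6-(triisopropylsilyloxy)phenyl]ethanone | OCC(=O)c1c(O[Si](C(C)C)(C(C)C)C(C)C)cc(OC)c(CC=C(C)C)c1O | intermediate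
6 | 4-(tert-butyldimethylsilyloxy)-3-methoxybenzaldehyde | COc1cc(C=O)ccc1O[Si](C)(C)C(C)(C)C | starting material
7 | 1-[4-methoxy-3-(3-methylbut-2-enyl)-6-(triisopropylsilyloxy)-2-(trimethylsilyloxy)phenyl]-2-(trimethylsilyloxy)ethanone (bis-trimethylsilyl ether of 5) | C[Si](C)(C)OCC(=O)c1c(O[Si](C(C)C)(C(C)C)C(C)C)cc(OC)c(CC=C(C)C)c1O[Si](C)(C)C | intermediate
8 | (±)-2-[4-(tert-butyldimethylsilyloxy)-3-methoxyphenyl]-8-methoxy-9-(3-methylbut-2-enyl)-6-(triisopropylsilyloxy)-4H-1,3-benzodioxepin-5-one (racemic at the acetal carbon) | O=C1COC(c2ccc(O[Si](C)(C)C(C)(C)C)c(OC)c2)Oc2c(CC=C(C)C)c(OC)cc(O[Si](C(C)C)(C(C)C)C(C)C)c21 | intermediate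
9 | (±)-2-[4-(tert-butyldimethylsilyloxy)-3-methoxyphenyl]-8-methoxy-9-(3-methylbut-2-enyl)-5-(triethylsilyloxy)-6-(triisopropylsilyloxy)-2H-1,3-benzodioxepine (racemic at the acetal carbon) | CC[Si](CC)(CC)OC1=COC(c2ccc(O[Si](C)(C)C(C)(C)C)c(OC)c2)Oc2c(CC=C(C)C)c(OC)cc(O[Si](C(C)C)(C(C)C)C(C)C)c21 | intermediate
10 | (2R,3S)-2-[4-(tert-butyldimethylsilyloxy)-3-methoxyphenyl]-7-methoxy-8-(3-methylbut-2-enyl)-3-(triethylsilyloxy)-5-(triisopropylsilyloxy)chroman-4-one (2,3-cis) | COc1cc([C@H]2Oc3c(CC=C(C)C)c(OC)cc(O[Si](C(C)C)(C(C)C)C(C)C)c3C(=O)[C@H]2O[Si](CC)(CC)CC)ccc1O[Si](C)(C)C(C)(C)C | intermediate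
11 | (2R,3S)-2-[4-(tert-butyldimethylsilyloxy)-3-methoxyphenyl]-3-hydroxy-7-methoxy-8-(3-methylbut-2-enyl)-5-(triisopropylsilyloxy)chroman-4-one (2,3-cis) | COc1cc([C@H]2Oc3c(CC=C(C)C)c(OC)cc(O[Si](C(C)C)(C(C)C)C(C)C)c3C(=O)[C@H]2O)ccc1O[Si](C)(C)C(C)(C)C | intermediate
12 | (2R,3R)-2-[4-(tert-butyldimethylsilyloxy)-3-methoxyphenyl]-3-hydroxy-7-methoxy-8-(3-methylbut-2-enyl)-5-(triisopropylsilyloxy)chroman-4-one (2,3-trans) | COc1cc([C@H]2Oc3c(CC=C(C)C)c(OC)cc(O[Si](C(C)C)(C(C)C)C(C)C)c3C(=O)[C@@H]2O)ccc1O[Si](C)(C)C(C)(C)C | intermediate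
13 | (2R,3R)-3,5-dihydroxy-2-(4-hydroxy-3-methoxyphenyl)-7-methoxy-8-(3-methylbut-2-enyl)chroman-4-one (2,3-trans) | COc1cc([C@H]2Oc3c(CC=C(C)C)c(OC)cc(O)c3C(=O)[C@@H]2O)ccc1O | target

Total step count: 7
Longest linear sequence: 7 steps (1 → 3 → 4 → 5 → 8 → 9 → 12 → 13)

Steps most likely to fail

Step 6. The ion pair may close without facial discrimination, the acetal may ionise at the aryl oxygen and simply re-close, the prenyl alkene may capture the cation in a Prins reaction, the catalyst acid may protodesilylate the enol ether back to 8, or the enolate may ring-open during the base equilibration. The fallback uses known chemistry, sets out from 4 and comes back at 12. The free phenol of 4 is converted into the methoxymethyl ether 1-[2-(methoxymethoxy)-4-methoxy-3-(3-methylbut-2-enyl)-6-(triisopropylsilyloxy)phenyl]ethanone F1 (NaH, MOMCl). Its lithium enolate (LiHMDS, THF, −78 °C) is added to aldehyde 6 to give the racemic aldol F2, which is dehydrated (MsCl, Et3N, then DBU) to the (E)-chalcone F3. Juliá–Colonna epoxidation (poly-L-leucine, urea–H2O2, DBU, THF) should give the (αR,βS)-epoxide F4. Dilute methanolic HCl at 0 °C then removes the methoxymethyl group, and the freed phenol opens the epoxide at the benzylic carbon in a 6-endo mode with inversion, which should give 12 with both silyl ethers intact.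

Step 4. The seven-membered aryl/alkyl acetal may fail to close, giving open-chain or oligomeric acetals that revert on work-up. The fallback forms the acetal by oxidation instead of condensation, sets out from 4 and comes back at 8. Aldehyde 6 is reduced (NaBH4, MeOH) to 4-(tert-butyldimethylsilyloxy)-3-methoxybenzyl alcohol F5, which is joined to phenol 4 under Mitsunobu conditions (PPh3, DIAD) to give the benzyl ether F6. Davis hydroxylation as in step 3 gives the α-hydroxy ketone F7. DDQ in dry CH2Cl2 over molecular sieves abstracts hydride from the electron-rich benzylic position, and the primary hydroxyl traps the aryloxy-stabilised cation to close the dioxepinone 8.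

Step 3. The enolate may add to the sulfonimine by-product, the product may be oxidised further, or the triisopropylsilyl group may migrate from the aryl oxygen to the enolate oxygen. The fallback sets out from 4 and comes back at 5. TMSOTf and Et3N convert the phenol and the ketone of 4 into the bis-silylated enol ether trimethyl({1-[4-methoxy-3-(3-methylbut-2-enyl)-6-(triisopropylsilyloxy)-2-(trimethylsilyloxy)phenyl]vinyl}oxy)silane F8. Rubottom oxidation with dimethyldioxirane at −78 °C (the enol ether reacts far faster than the prenyl alkene), followed by methanolic citric acid, should give 5.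

Further compounds
F1 | step 6 | 1-[2-(methoxymethoxy)-4-methoxy-3-(3-methylbut-2-enyl)-6-(triisopropylsilyloxy)phenyl]ethanone | CC(=O)c1c(OCOC)c(CC=C(C)C)c(OC)cc1O[Si](C(C)C)(C(C)C)C(C)C
F2 | step 6 | (±)-3-[4-(tert-butyldimethylsilyloxy)-3-methoxyphenyl]-3-hydroxy-1-[2-(methoxymethoxy)-4-methoxy-3-(3-methylbut-2-enyl)-6-(triisopropylsilyloxy)phenyl]propan-1-one | O=C(CC(O)c1ccc(O[Si](C)(C)C(C)(C)C)c(OC)c1)c1c(OCOC)c(CC=C(C)C)c(OC)cc1O[Si](C(C)C)(C(C)C)C(C)C
F3 | step 6 | (E)-3-[4-(tert-butyldimethylsilyloxy)-3-methoxyphenyl]-1-[2-(methoxymethoxy)-4-methoxy-3-(3-methylbut-2-enyl)-6-(triisopropylsilyloxy)phenyl]prop-2-en-1-one | O=C(/C=C/c1ccc(O[Si](C)(C)C(C)(C)C)c(OC)c1)c1c(OCOC)c(CC=C(C)C)c(OC)cc1O[Si](C(C)C)(C(C)C)C(C)C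
F4 | step 6 | [(2R,3S)-3-[4-(tert-butyldimethylsilyloxy)-3-methoxyphenyl]oxiran-2-yl][2-(methoxymethoxy)-4-methoxy-3-(3-methylbut-2-enyl)-6-(triisopropylsilyloxy)phenyl]methanone | O=C([C@@H]1O[C@H]1c1ccc(O[Si](C)(C)C(C)(C)C)c(OC)c1)c1c(OCOC)c(CC=C(C)C)c(OC)cc1O[Si](C(C)C)(C(C)C)C(C)C
F5 | step 4 | 4-(tert-butyldimethylsilyloxy)-3-methoxybenzyl alcohol | COc1cc(CO)ccc1O[Si](C)(C)C(C)(C)C
F6 | step 4 | 1-[2-{[4-(tert-butyldimethylsilyloxy)-3-methoxyphenyl]methoxy}-4-methoxy-3-(3-methylbut-2-enyl)-6-(triisopropylsilyloxy)phenyl]ethanone | CC(=O)c1c(OCc2ccc(O[Si](C)(C)C(C)(C)C)c(OC)c2)c(CC=C(C)C)c(OC)cc1O[Si](C(C)C)(C(C)C)C(C)C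
F7 | step 4 | 1-[2-{[4-(tert-butyldimethylsilyloxy)-3-methoxyphenyl]methoxy}-4-methoxy-3-(3-methylbut-2-enyl)-6-(triisopropylsilyloxy)phenyl]-2-hydroxyethanone | OCC(=O)c1c(OCc2ccc(O[Si](C)(C)C(C)(C)C)c(OC)c2)c(CC=C(C)C)c(OC)cc1O[Si](C(C)C)(C(C)C)C(C)C
F8 | step 3 | trimethyl({1-[4-methoxy-3-(3-methylbut-2-enyl)-6-(triisopropylsilyloxy)-2-(trimethylsilyloxy)phenyl]vinyl}oxy)silane | C=C(O[Si](C)(C)C)c1c(O[Si](C(C)C)(C(C)C)C(C)C)cc(OC)c(CC=C(C)C)c1O[Si](C)(C)C
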